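**Retrosynthetic overview**
- The aryl ring is bought. The ester C–O bond is cut last: target ⇒ dienol 18 + O-acetylvanillic acid 19. The only ring to build is the 11-membered carbocycle.
- The carbocycle is not closed as an 11-ring. The bond between the carbinol carbon (ring C1) and the methyl-bearing alkene carbon (ring C2) comes from a 1,2-metallate ring contraction of a 12-membered cyclic boronate complex 16, in which boron bridges these two atoms. Ring order: 12-membered boracycle first, then the 11-membered carbocycle.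
- Enabling feature: ring C1 is a secondary allylic carbinol bonded directly to sp2 ring C2 of the Z-trisubstituted alkene. C1 can therefore be carried as a stereodefined B,O-substituted carbon (C–O from C–B with retention), and C2 as an alkenyl group that migrates from boron with its Z geometry intact.
- Acyclic precursor 14 ⇒ Z-selective iodo-Wittig (chain C10=C11), sparteine-controlled lithiation–borylation (chain C1), and Cu-catalysed sp3–sp3 coupling (C5–C6) of allylic bromide 4 (E alkene from SeO2 oxidation of 1) with the Grignard reagent from diol 5.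

Key step: step 11

Remark: "chain C1–C12" means the dodeca-3,10-dienyl chain of 14; chain C1 and C11 become ring C1 and C2 of 18.

**Step 1**
Reactants: 1 4-methylpent-3-en-1-ol
Product: 2 4-methylpent-3-en-1-yl N,N-diisopropylcarbamate
Conditions: iPr2NCOCl, Et3N, CH2Cl2, reflux
Reagents that add atoms: N,N-diisopropylcarbamoyl chloride, CC(C)N(C(C)C)C(=O)Cl
Why: O-carbamoylation of a primary alcohol; the hindered carbamate protects O1 now and later serves as directing group and leaving group at chain C1.

**Step 2**
Reactants: 2 4-methylpent-3-en-1-yl N,N-diisopropylcarbamate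
Product: 3 (E)-5-hydroxy-4-methylpent-3-en-1-yl N,N-diisopropylcarbamate
Conditions: SeO2 (cat.), t-BuOOH, salicylic acid (cat.), CH2Cl2, rt
Reagents that add atoms: tert-butyl hydroperoxide, CC(C)(C)OO (the oxygen is passed on by the SeO2 catalyst, O=[Se]=O)
Why: Riley allylic oxidation (ene reaction, then [2,3]-shift) of a trisubstituted alkene attacks the methyl group trans to the chain, which should fix the E geometry of the future ring C9=C10 alkene.

**Step 3**
Reactants: 3 (E)-5-hydroxy-4-methylpent-3-en-1-yl N,N-diisopropylcarbamate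
Product: 4 (E)-5-bromo-4-methylpent-3-en-1-yl N,N-diisopropylcarbamate
Conditions: CBr4, PPh3, CH2Cl2, 0 °C
Reagents that add atoms: carbon tetrabromide, BrC(Br)(Br)Br
Why: Appel reaction of a primary allylic alcohol under neutral conditions should give the primary allylic bromide without allylic shift or loss of E geometry.

**Step 4**
Reactants: 5 3,3-dimethylpentane-1,5-diol
Product: 6 5-[(tert-butyldimethylsilyl)oxy]-3,3-dimethylpentan-1-ol
Conditions: NaH (1 equiv), THF, rt; TBSCl
Reagents that add atoms: tert-butyldimethylsilyl chloride, CC(C)(C)[Si](C)(C)Cl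
Why: monosilylation of a symmetric diol through its sparingly soluble monosodium alkoxide desymmetrises the gem-dimethyl C5 unit (chain C6–C10).

**Step 5**
Reactants: 6 5-[(tert-butyldimethylsilyl)oxy]-3,3-dimethylpentan-1-ol
Product: 7 [(5-bromo-3,3-dimethylpentyl)oxy](tert-butyl)dimethylsilane
Conditions: CBr4, PPh3, CH2Cl2, 0 °C
Reagents that add atoms: carbon tetrabromide, BrC(Br)(Br)Br
Why: Appel bromination of the free primary alcohol; the silyl ether tolerates the neutral conditions.

**Step 6**
Reactants: 7 [(5-bromo-3,3-dimethylpentyl)oxy](tert-butyl)dimethylsilane; 4 (E)-5-bromo-4-methylpent-3-en-1-yl N,N-diisopropylcarbamate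
Product: 9 (E)-10-[(tert-butyldimethylsilyl)oxy]-4,8,8-trimethyldec-3-en-1-yl N,N-diisopropylcarbamate, via Grignard reagent 8 (not isolated)
Conditions: Mg, THF, 40 °C; then 4, Li2CuCl4 (cat.), THF, −78 → 0 °C
Reagents that add atoms: none
Why: copper-catalysed cross-coupling of a primary alkyl Grignard reagent with a primary allylic bromide should go by direct (α) substitution with retention of the E alkene and forms the C5–C6 bond; the diisopropylcarbamate is inert to the Grignard reagent.

**Step 7**
Reactants: 9 (E)-10-[(tert-butyldimethylsilyl)oxy]-4,8,8-trimethyldec-3-en-1-yl N,N-diisopropylcarbamate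
Product: 11 (S,E)-10-[(tert-butyldimethylsilyl)oxy]-4,8,8-trimethyl-1-(4,4,5,5-tetramethyl-1,3,2-dioxaborolan-2-yl)dec-3-en-1-yl N,N-diisopropylcarbamate, via lithiated carbamate 10 (not isolated)
Conditions: s-BuLi, (−)-sparteine, Et2O, −78 °C; i-PrOBpin, −78 °C → rt; aq. NH4Cl
Reagents that add atoms: 2-isopropoxy-4,4,5,5-tetramethyl-1,3,2-dioxaborolane, CC(C)OB1OC(C)(C)C(C)(C)O1
Why: sparteine-mediated asymmetric α-lithiation of an O-alkyl carbamate (lithiation–borylation) removes the pro-S proton, and the configurationally stable organolithium is borylated with retention, which should set the (S)-configured B,O-carbon.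

**Step 8**
Reactants: 11 the (S)-α-boryl carbamate silyl ether
Product: 12 (S,E)-10-hydroxy-4,8,8-trimethyl-1-(4,4,5,5-tetramethyl-1,3,2-dioxaborolan-2-yl)dec-3-en-1-yl N,N-diisopropylcarbamate
Conditions: CSA (cat.), MeOH–CH2Cl2, 0 °C
Reagents that add atoms: none
Why: acid-catalysed methanolysis of a primary TBS ether; fluoride is avoided because it would complex the boronic ester, while pinacol boronate and carbamate tolerate mild acid.

**Step 9**
Reactants: 12 the (S)-hydroxy α-boryl carbamate
Product: 13 (S,E)-4,8,8-trimethyl-10-oxo-1-(4,4,5,5-tetramethyl-1,3,2-dioxaborolan-2-yl)dec-3-en-1-yl N,N-diisopropylcarbamate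
Conditions: Dess–Martin periodinane, CH2Cl2, rt
Reagents that add atoms: none
Why: Dess–Martin oxidation of a primary alcohol to the aldehyde leaves the C–B bond, the alkene and the stereocentre untouched.

**Step 10**
Reactants: 13 the (S)-aldehyde
Product: 14 (1S,3E,10Z)-11-iodo-4,8,8-trimethyl-1-(4,4,5,5-tetramethyl-1,3,2-dioxaborolan-2-yl)dodeca-3,10-dien-1-yl N,N-diisopropylcarbamate
Conditions: EtPPh3I, n-BuLi, THF; I2, −78 °C; NaHMDS, −20 °C; then 13, −78 °C → rt
Reagents that add atoms: (1-iodoethylidene)triphenylphosphorane, CC(I)=P(c1ccccc1)(c1ccccc1)c1ccccc1, made in the flask from ethyltriphenylphosphonium iodide, CC[P+](c1ccccc1)(c1ccccc1)c1ccccc1.[I-], and iodine, II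
Why: Z-selective α-iodo Wittig olefination (Stork–Zhao type) of an aldehyde should give the 2-iodo-2-alkene with iodine cis to the chain, which is the geometry needed for the ring 2Z alkene; the aldehyde should outcompete the weakly Lewis-acidic pinacol boronate for the ylide at −78 °C.

**Step 11**
Reactants: 14 the (1S,3E,10Z)-iodo α-boryl carbamate
Product: 18 (1R,2Z,9E)-2,5,5,9-tetramethylcycloundeca-2,9-dien-1-ol, via alkenyllithium 15 (not isolated), via cyclic boronate complex 16 (not isolated), via allylic boronic ester 17 (not isolated)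
Conditions: t-BuLi (2 equiv), THF–Et2O, −100 °C, ca. 2 mM; −78 → 40 °C; then NaOH, H2O2, 0 °C
Reagents that add atoms: hydrogen peroxide, OO
Why: Proposed new method: iodine–lithium exchange gives the configurationally stable alkenyllithium 15, which adds to the tethered boronic ester and closes a 12-membered cyclic boronate complex 16 by C–B bond formation (boron bridges chain C1 and C11); on warming, the alkenyl carbon migrates from boron to C1 anti-periplanar to the departing carbamate (1,2-metallate shift), which forms the C1–C11 bond, pushes boron out of the ring and so contracts the 12-membered boracycle to the 11-membered carbocycle 17, whose C–B bond is then oxidised to C–OH. The closest known reactions are the stereospecific substitution of enantioenriched α-carbamoyloxy boronic esters by organolithium or Grignard reagents through boronate complexes (lithiation–borylation chemistry) and boronate formation by halogen–lithium exchange in the presence of a boronic ester; new here is that the boronate is a 12-membered ring and that the 1,2-shift serves as a ring contraction. The only new stereocentre, ring C1, is controlled by the (S)-configured B,O-carbon of 14: the 1,2-shift inverts it and the oxidation retains it, which should give 1R. The Z geometry should be carried over unchanged because both the alkenyllithium and the migrating alkenyl group keep their configuration. The step needs the exchange to outrun attack of t-BuLi on the hindered pinacol boronate and on the diisopropylcarbamate, and ring closure to outrun boronate formation between molecules; −100 °C, exactly two equivalents of t-BuLi and high dilution are meant to secure this.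

**Step 12**
Reactants: 18 (1R,2Z,9E)-2,5,5,9-tetramethylcycloundeca-2,9-dien-1-ol; 19 4-acetoxy-3-methoxybenzoic acid
Product: 20 (1R,2Z,9E)-2,5,5,9-tetramethylcycloundeca-2,9-dien-1-yl 4-acetoxy-3-methoxybenzoate
Conditions: DCC, DMAP, CH2Cl2, 0 °C → rt
Reagents that add atoms: none
Why: Steglich esterification acylates the secondary allylic alcohol at oxygen, so C1 keeps its R configuration; the phenol is masked as its acetate.

**Step 13**
Reactants: 20 the O-acetyl ester
Product: 21 (1R,2Z,9E)-2,5,5,9-tetramethylcycloundeca-2,9-dien-1-yl 4-hydroxy-3-methoxybenzoate (target)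
Conditions: pyrrolidine, CH2Cl2, 0 °C
Reagents that add atoms: none
Why: chemoselective aminolysis of the aryl acetate, which is far more reactive than the hindered secondary alkyl benzoate, should free the phenol without touching the ester or the alkenes.

**Compound list**
1 | 4-methylpent-3-en-1-ol | CC(C)=CCCO | starting material
2 | 4-methylpent-3-en-1-yl N,N-diisopropylcarbamate | CC(C)=CCCOC(=O)N(C(C)C)C(C)C | intermediate
3 | (E)-5-hydroxy-4-methylpent-3-en-1-yl N,N-diisopropylcarbamate | OC/C(C)=C/CCOC(=O)N(C(C)C)C(C)C | intermediate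
4 | (E)-5-bromo-4-methylpent-3-en-1-yl N,N-diisopropylcarbamate | BrC/C(C)=C/CCOC(=O)N(C(C)C)C(C)C | intermediate
5 | 3,3-dimethylpentane-1,5-diol | OCCC(C)(C)CCO | starting material
6 | 5-[(tert-butyldimethylsilyl)oxy]-3,3-dimethylpentan-1-ol | OCCC(C)(C)CCO[Si](C)(C)C(C)(C)C | intermediate
7 | [(5-bromo-3,3-dimethylpentyl)oxy](tert-butyl)dimethylsilane | BrCCC(C)(C)CCO[Si](C)(C)C(C)(C)C | intermediate
8 | {5-[(tert-butyldimethylsilyl)oxy]-3,3-dimethylpentyl}magnesium bromide | Br[Mg]CCC(C)(C)CCO[Si](C)(C)C(C)(C)C | intermediate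
9 | (E)-10-[(tert-butyldimethylsilyl)oxy]-4,8,8-trimethyldec-3-en-1-yl N,N-diisopropylcarbamate | CC(C)N(C(C)C)C(=O)OCC/C=C(\C)CCCC(C)(C)CCO[Si](C)(C)C(C)(C)C | intermediate
10 | (S,E)-10-[(tert-butyldimethylsilyl)oxy]-1-lithio-4,8,8-trimethyldec-3-en-1-yl N,N-diisopropylcarbamate (sparteine complex) | CC(C)N(C(C)C)C(=O)O[C@@H]([Li])C/C=C(\C)CCCC(C)(C)CCO[Si](C)(C)C(C)(C)C | intermediate
11 | (S,E)-10-[(tert-butyldimethylsilyl)oxy]-4,8,8-trimethyl-1-(4,4,5,5-tetramethyl-1,3,2-dioxaborolan-2-yl)dec-3-en-1-yl N,N-diisopropylcarbamate | CC(C)N(C(C)C)C(=O)O[C@@H](B1OC(C)(C)C(C)(C)O1)C/C=C(\C)CCCC(C)(C)CCO[Si](C)(C)C(C)(C)C | intermediate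
12 | (S,E)-10-hydroxy-4,8,8-trimethyl-1-(4,4,5,5-tetramethyl-1,3,2-dioxaborolan-2-yl)dec-3-en-1-yl N,N-diisopropylcarbamate | CC(C)N(C(C)C)C(=O)O[C@@H](B1OC(C)(C)C(C)(C)O1)C/C=C(\C)CCCC(C)(C)CCO | intermediate
13 | (S,E)-4,8,8-trimethyl-10-oxo-1-(4,4,5,5-tetramethyl-1,3,2-dioxaborolan-2-yl)dec-3-en-1-yl N,N-diisopropylcarbamate | CC(C)N(C(C)C)C(=O)O[C@@H](B1OC(C)(C)C(C)(C)O1)C/C=C(\C)CCCC(C)(C)CC=O | intermediate
14 | (1S,3E,10Z)-11-iodo-4,8,8-trimethyl-1-(4,4,5,5-tetramethyl-1,3,2-dioxaborolan-2-yl)dodeca-3,10-dien-1-yl N,N-diisopropylcarbamate | CC(C)N(C(C)C)C(=O)O[C@@H](B1OC(C)(C)C(C)(C)O1)C/C=C(\C)CCCC(C)(C)C/C=C(/C)I | intermediate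
15 | alkenyllithium from 14 (lithium in place of iodine, cis to the chain CH2, other stereoelements as in 14) | CC(C)N(C(C)C)C(=O)O[C@@H](B1OC(C)(C)C(C)(C)O1)C/C=C(\C)CCCC(C)(C)C/C=C(/C)[Li] | intermediate
16 | lithium salt of the 12-membered cyclic pinacol boronate complex: tetracoordinate boron bridges the alkenyl carbon and the (S)-carbamoyloxy carbon; ring alkenes and methyl groups as in 14 | [Li+].CC(C)N(C(C)C)C(=O)O[C@@H]1C/C=C(\C)CCCC(C)(C)C/C=C(/C)[B-]12OC(C)(C)C(C)(C)O2 | intermediate
17 | 2-[(1R,2Z,9E)-2,5,5,9-tetramethylcycloundeca-2,9-dien-1-yl]-4,4,5,5-tetramethyl-1,3,2-dioxaborolane | CC1(C)OB(OC1(C)C)[C@@H]2C/C=C(\C)CCCC(C)(C)C/C=C\2C | intermediate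
18 | (1R,2Z,9E)-2,5,5,9-tetramethylcycloundeca-2,9-dien-1-ol | O[C@@H]1C/C=C(\C)CCCC(C)(C)C/C=C\1C | intermediate
19 | 4-acetoxy-3-methoxybenzoic acid | COc1cc(C(=O)O)ccc1OC(C)=O | starting material
20 | (1R,2Z,9E)-2,5,5,9-tetramethylcycloundeca-2,9-dien-1-yl 4-acetoxy-3-methoxybenzoate | COc1cc(C(=O)O[C@@H]2C/C=C(\C)CCCC(C)(C)C/C=C\2C)ccc1OC(C)=O | intermediate
21 | (1R,2Z,9E)-2,5,5,9-tetramethylcycloundeca-2,9-dien-1-yl 4-hydroxy-3-methoxybenzoate | COc1cc(C(=O)O[C@@H]2C/C=C(\C)CCCC(C)(C)C/C=C\2C)ccc1O | target

**Step count**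
Total steps: 13. Longest linear sequence: 11 steps (steps 1–3 and 6–13; the branch 4–5 joins at step 6).

**Steps most likely to fail**

1. Step 11 (proposed new method). t-BuLi may add to boron before the iodine–lithium exchange is complete, or the alkenyllithium may form boronate complexes between molecules faster than it closes the 12-membered ring. The fallback uses known chemistry and closes the carbocycle directly, giving up the ring contraction. It sets out from 14. Buffered oxidation (H2O2, pH 7 phosphate, THF) of the α-carbamoyloxy boronate should release the aldehyde (3E,10Z)-11-iodo-4,8,8-trimethyldodeca-3,10-dienal F1. An intramolecular Nozaki–Hiyama–Kishi reaction (CrCl2, NiCl2 cat., DMSO–THF, high dilution) should then give racemic (2Z,9E)-2,5,5,9-tetramethylcycloundeca-2,9-dien-1-ol F2. Dess–Martin oxidation to (2Z,9E)-2,5,5,9-tetramethylcycloundeca-2,9-dien-1-one F3, followed by Corey–Bakshi–Shibata reduction with the (S)-oxazaborolidine (alkenyl as the large group), should return to the route at 18.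

2. Step 10. The iodo-ylide olefination may lose Z selectivity, or the ylide may be captured by the boronic ester. The fallback sets out from 13. Ramirez dibromo-olefination (CBr4, PPh3, Zn) should give the (S,E)-11,11-dibromo-4,8,8-trimethyl-1-(pinacolboryl)undeca-3,10-dien-1-yl N,N-diisopropylcarbamate F4. Palladium-catalysed trans-selective mono-methylation (Negishi coupling with MeZnCl) should then give the (1S,3E,10Z)-11-bromo-4,8,8-trimethyl-1-(pinacolboryl)dodeca-3,10-dien-1-yl N,N-diisopropylcarbamate F5, with bromine cis to the chain. Bromine–lithium exchange with t-BuLi enters the key step at alkenyllithium 15, and the fallback comes back to the route at 18.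

3. Step 6. The copper-catalysed coupling may suffer allylic transposition (attack at the γ-carbon), E/Z scrambling of the allyl partner, or homocoupling. The fallback sets out from 7 and 4. Displacement of bromide in 7 with sodium benzenesulfinate (DMF, 60 °C) should give tert-butyldimethyl{[3,3-dimethyl-5-(phenylsulfonyl)pentyl]oxy}silane F6. Deprotonation (n-BuLi, THF, −78 °C) and alkylation with 4 should give (E)-10-[(tert-butyldimethylsilyl)oxy]-4,8,8-trimethyl-6-(phenylsulfonyl)dec-3-en-1-yl N,N-diisopropylcarbamate F7. Reductive desulfonylation (Na/Hg, Na2HPO4, MeOH, −20 °C) comes back to the route at 9.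

**Further compounds**
F1 | step 11 | (3E,10Z)-11-iodo-4,8,8-trimethyldodeca-3,10-dienal | O=CC/C=C(\C)CCCC(C)(C)C/C=C(/C)I
F2 | step 11 | racemic (2Z,9E)-2,5,5,9-tetramethylcycloundeca-2,9-dien-1-ol | OC1C/C=C(\C)CCCC(C)(C)C/C=C\1C
F3 | step 11 | (2Z,9E)-2,5,5,9-tetramethylcycloundeca-2,9-dien-1-one | O=C1C/C=C(\C)CCCC(C)(C)C/C=C\1C
F4 | step 10 | (S,E)-11,11-dibromo-4,8,8-trimethyl-1-(4,4,5,5-tetramethyl-1,3,2-dioxaborolan-2-yl)undeca-3,10-dien-1-yl N,N-diisopropylcarbamate | CC(C)N(C(C)C)C(=O)O[C@@H](B1OC(C)(C)C(C)(C)O1)C/C=C(\C)CCCC(C)(C)CC=C(Br)Br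
F5 | step 10 | (1S,3E,10Z)-11-bromo-4,8,8-trimethyl-1-(4,4,5,5-tetramethyl-1,3,2-dioxaborolan-2-yl)dodeca-3,10-dien-1-yl N,N-diisopropylcarbamate | CC(C)N(C(C)C)C(=O)O[C@@H](B1OC(C)(C)C(C)(C)O1)C/C=C(\C)CCCC(C)(C)C/C=C(/C)Br
F6 | step 6 | tert-butyldimethyl{[3,3-dimethyl-5-(phenylsulfonyl)pentyl]oxy}silane | O=S(=O)(CCC(C)(C)CCO[Si](C)(C)C(C)(C)C)c1ccccc1
F7 | step 6 | (E)-10-[(tert-butyldimethylsilyl)oxy]-4,8,8-trimethyl-6-(phenylsulfonyl)dec-3-en-1-yl N,N-diisopropylcarbamate | CC(C)N(C(C)C)C(=O)OCC/C=C(\C)CC(CC(C)(C)CCO[Si](C)(C)C(C)(C)C)S(=O)(=O)c1ccccc1
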